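The isoflavone is disconnected at C2: O1–C2 and C2–C3 of ring C are made together by inserting one carbon between a benzylic CH2 and an enol oxygen. The step uses the fact that on ring A the pyranone oxygen O1 (at C8a) lies 1,3 to the C7 hydroxyl, with the C4 carbonyl attached at C4a next to C8a. A 3-alkoxycyclohex-2-enone acylated at C6 has exactly this arrangement, so ring A is carried as a cyclohexenone and dehydrogenated afterwards. The precursor is a 6-(arylacetyl)-3-ethoxycyclohex-2-enone whose aryl group is ring B with its catechol tied up as an acetonide.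

Key step: step 9

Remark: the target has no stereocentre; the sp3 centres that appear on the way (Claisen dienone, diketone precursor) are racemic and are later flattened. Ar = 7-methoxy-2,2-dimethyl-6-(2-methylbut-3-en-2-yl)-1,3-benzodioxol-4-yl, that is ring B with O2′/O3′ as acetonide, O4′ methylated and the 1,1-dimethylallyl group at C5′. Chromone numbering is used for rings A and C.

Ring B is built in a regiochemically unambiguous order: the allyl group is placed by Claisen rearrangement first, and bromine is then introduced by directed lithiation at the only ring hydrogen ortho to oxygen. Electrophilic bromination of the free phenol 2 is avoided because attack ortho to the hydroxyl (para to a dioxole oxygen) competes with attack para to it.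

Step 1
Reactants: 1 pyrogallol (benzene-1,2,3-triol)
Product: 2 2,2-dimethyl-1,3-benzodioxol-4-ol
Conditions: Me2C(OMe)2, TsOH·H2O (cat.), toluene, reflux, MeOH distilled off
Reagents that add atoms: 2,2-dimethoxypropane, COC(C)(C)OC
Why: Acid-catalysed transketalisation should join two adjacent hydroxyls in the five-membered ketal and leave the third, the future O4′, as the only free phenol.

Step 2
Reactants: 2 2,2-dimethyl-1,3-benzodioxol-4-ol; 3 prenyl bromide (1-bromo-3-methylbut-2-ene)
Product: 4 2,2-dimethyl-4-[(3-methylbut-2-en-1-yl)oxy]-1,3-benzodioxole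
Conditions: K2CO3, acetone, reflux
Reagents that add atoms: none
Why: Williamson ether synthesis, the phenoxide displacing bromide at the primary allylic carbon (SN2) under conditions that favour O-alkylation.

Step 3
Reactants: 4 2,2-dimethyl-4-[(3-methylbut-2-en-1-yl)oxy]-1,3-benzodioxole
Product: 6 2,2-dimethyl-5-(2-methylbut-3-en-2-yl)-1,3-benzodioxol-4-ol, via ortho-dienone 5 (not isolated)
Conditions: PhNEt2, 190 °C, argon, sealed vessel
Reagents that add atoms: none
Why: Aromatic Claisen rearrangement, in which the [3,3] shift bonds the tertiary allyl terminus to C5, the only ortho carbon bearing hydrogen, and dienone 5 then tautomerises to the phenol, the basic solvent speeding this enolisation relative to onward Cope migration to the para carbon.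

Step 4
Reactants: 6 2,2-dimethyl-5-(2-methylbut-3-en-2-yl)-1,3-benzodioxol-4-ol
Product: 7 4-methoxy-2,2-dimethyl-5-(2-methylbut-3-en-2-yl)-1,3-benzodioxole
Conditions: MeI, K2CO3, DMF, rt
Reagents that add atoms: iodomethane, CI
Why: Williamson O-methylation under base-only conditions, which avoids acid-induced closure of the phenol on to the neighbouring alkene and blocks that oxygen for the rest of the route.

Step 5
Reactants: 7 4-methoxy-2,2-dimethyl-5-(2-methylbut-3-en-2-yl)-1,3-benzodioxole
Product: 9 4-bromo-7-methoxy-2,2-dimethyl-6-(2-methylbut-3-en-2-yl)-1,3-benzodioxole (Ar–Br), via aryllithium 8 (not isolated)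
Conditions: s-BuLi, TMEDA, THF, −78 → −40 °C; BrCH2CH2Br, −78 °C → rt
Reagents that add atoms: 1,2-dibromoethane, BrCCBr
Why: Directed ortho-metalation, since C7–H of 7 is the only ring hydrogen ortho to an oxygen (the dioxole oxygen) while the other hydrogen sits beside the tert-alkyl group, followed by bromine transfer from 1,2-dibromoethane with loss of ethene.

Step 6
Reactants: 9 Ar–Br; 10 diethyl malonate
Product: 11 diethyl 2-(Ar)propanedioate
Conditions: Pd(OAc)2 (3 mol %), P(t-Bu)3·HBF4 (6 mol %), K3PO4, toluene, 90 °C
Reagents that add atoms: none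
Why: Palladium-catalysed α-arylation of a malonate enolate (oxidative addition to zerovalent palladium, enolate binding, reductive elimination) under a mild phosphate base, with the hindered vinyl group meta to the reacting carbon and unable to intercept the arylpalladium species.

Step 7
Reactants: 11 diethyl 2-(Ar)propanedioate
Product: 13 2-(Ar)acetic acid, via arylmalonic acid 12 (not isolated)
Conditions: NaOH, EtOH–H2O, 80 °C; 1 M HCl to pH 2, 0 °C; toluene, 90 °C
Reagents that add atoms: sodium hydroxide, [Na+].[OH-]
Why: Ester saponification followed by thermal decarboxylation of the arylmalonic acid through its cyclic six-membered transition state, the ketal tolerating brief cold dilute acid.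

Step 8
Reactants: 13 2-(Ar)acetic acid; 14 3-ethoxycyclohex-2-en-1-one
Product: 17 rac-3-ethoxy-6-[2-(Ar)acetyl]cyclohex-2-en-1-one, via acyl imidazolide 15 (not isolated), via lithium dienolate 16 (not isolated)
Conditions: 13, CDI, THF, rt; added to 14 (3.3 equiv) + LiN(i-Pr)2 (3.3 equiv), THF, −78 → −20 °C; AcOH quench
Reagents that add atoms: none
Why: Kinetic deprotonation of the vinylogous ester occurs at C6 (α′) and the lithium dienolate is C-acylated by the imidazolide (crossed Claisen-type acylation), the excess enolate absorbing the imidazole N–H and the acidic, largely enolised β-diketone that forms.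

Step 9
Reactants: 17 rac-3-ethoxy-6-[2-(Ar)acetyl]cyclohex-2-en-1-one
Product: 19 7-ethoxy-3-(Ar)-5,6-dihydro-4H-chromen-4-one, via enaminone 18 (not isolated)
Conditions: t-BuOCH(NMe2)2 (2 equiv), toluene, 80 °C; then AcOH, 50 °C
Reagents that add atoms: tert-butoxybis(dimethylamino)methane, CN(C)C(OC(C)(C)C)N(C)C
Why: The aminal ester ionises to a formamidinium ion and tert-butoxide, and condensation at the CH2 between the exocyclic carbonyl and ring B, with loss of tert-butanol and dimethylamine, gives enaminone 18 and with it the C2–C3 bond. After acidification the enol oxygen of the ring ketone (the future O1) adds to the aminomethylene carbon and dimethylamine is expelled (conjugate addition–elimination), which forms O1–C2 and closes ring C as a 4-pyranone. The closest known reactions are the formamide acetal syntheses of isoflavones from 2-hydroxydeoxybenzoins and of tetrahydrochromen-4-ones from 2-acylcyclohexanones and 2-acylcyclohexane-1,3-diones. Ring C closes in the 6-endo-trig mode, since the attacked C2=C3 bond lies inside the new ring. No stereocentre is formed, and the racemic centre C6 of 17 becomes the sp2 carbon C4a. The step needs site selectivity for the benzylic CH2: the C6 methine has one hydrogen and cannot give an enamine, C4–H2 is only vinylogously activated, the reagent cannot O-alkylate the enol, the acetonide keeps the 2′-oxygen from competing for C2, and any exchange of the C7 ethoxy group by dimethylamine would converge on the same dione in the following hydrolysis.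

Step 10
Reactants: 19 7-ethoxy-3-(Ar)-5,6-dihydro-4H-chromen-4-one
Product: 20 3-(Ar)-5,6-dihydro-4H-chromene-4,7(8H)-dione
Conditions: 1 M HCl, THF, rt
Reagents that add atoms: water, O
Why: Acid-catalysed hydrolysis of a doubly vinylogous ester (protonation at the C4 carbonyl, water adding at C7, ethanol leaving) should give the dione, which equilibrates with its 7-hydroxy dienol, while the aryl ketal is far slower to hydrolyse under these conditions.

Step 11
Reactants: 20 3-(Ar)-5,6-dihydro-4H-chromene-4,7(8H)-dione
Product: 21 7-hydroxy-3-(Ar)-4H-chromen-4-one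
Conditions: DDQ (1.1 equiv), 1,4-dioxane, rt → 60 °C
Reagents that add atoms: none
Why: Quinone dehydrogenation, in which the dienol tautomer of 20 is a cyclohexa-1,3-diene that loses hydride from C5 to a cation stabilised by O1 and the C7 oxygen and then a proton from C6 to give the phenol, the catechol still being masked and ring B carrying no benzylic hydrogen.

Step 12
Reactants: 21 7-hydroxy-3-(Ar)-4H-chromen-4-one
Product: 22 3-[2,3-dihydroxy-4-methoxy-5-(2-methylbut-3-en-2-yl)phenyl]-7-hydroxy-4H-chromen-4-one (target)
Conditions: 3 M HCl, MeOH–THF, 60 °C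
Reagents that add atoms: none
Why: Acid-catalysed ketal hydrolysis should release acetone and the catechol, dilute mineral acid being unable to protonate the monosubstituted alkene at a useful rate and the methylated O4′ being unable to close on it.

Compound list

1 | pyrogallol (benzene-1,2,3-triol) | Oc1cccc(O)c1O | starting material
2 | 2,2-dimethyl-1,3-benzodioxol-4-ol | CC1(C)Oc2cccc(O)c2O1 | intermediate
3 | prenyl bromide (1-bromo-3-methylbut-2-ene) | CC(C)=CCBr | starting material
4 | 2,2-dimethyl-4-[(3-methylbut-2-en-1-yl)oxy]-1,3-benzodioxole | CC(C)=CCOc1cccc2OC(C)(C)Oc12 | intermediate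
5 | rac-2,2-dimethyl-5-(2-methylbut-3-en-2-yl)-1,3-benzodioxol-4(5H)-one (not isolated) | O=C1C(C(C)(C)C=C)C=CC2=C1OC(C)(C)O2 | intermediate
6 | 2,2-dimethyl-5-(2-methylbut-3-en-2-yl)-1,3-benzodioxol-4-ol | C=CC(C)(C)c1ccc2OC(C)(C)Oc2c1O | intermediate
7 | 4-methoxy-2,2-dimethyl-5-(2-methylbut-3-en-2-yl)-1,3-benzodioxole | C=CC(C)(C)c1ccc2OC(C)(C)Oc2c1OC | intermediate
8 | [7-methoxy-2,2-dimethyl-6-(2-methylbut-3-en-2-yl)-1,3-benzodioxol-4-yl]lithium (not isolated) | [Li]c1cc(C(C)(C)C=C)c(OC)c2OC(C)(C)Oc12 | intermediate
9 | 4-bromo-7-methoxy-2,2-dimethyl-6-(2-methylbut-3-en-2-yl)-1,3-benzodioxole | Brc1cc(C(C)(C)C=C)c(OC)c2OC(C)(C)Oc12 | intermediate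
10 | diethyl malonate | CCOC(=O)CC(=O)OCC | starting material
11 | diethyl 2-[7-methoxy-2,2-dimethyl-6-(2-methylbut-3-en-2-yl)-1,3-benzodioxol-4-yl]propanedioate | CCOC(=O)C(C(=O)OCC)c1cc(C(C)(C)C=C)c(OC)c2OC(C)(C)Oc12 | intermediate
12 | 2-[7-methoxy-2,2-dimethyl-6-(2-methylbut-3-en-2-yl)-1,3-benzodioxol-4-yl]propanedioic acid (not isolated) | OC(=O)C(C(=O)O)c1cc(C(C)(C)C=C)c(OC)c2OC(C)(C)Oc12 | intermediate
13 | 2-[7-methoxy-2,2-dimethyl-6-(2-methylbut-3-en-2-yl)-1,3-benzodioxol-4-yl]acetic acid | OC(=O)Cc1cc(C(C)(C)C=C)c(OC)c2OC(C)(C)Oc12 | intermediate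
14 | 3-ethoxycyclohex-2-en-1-one | CCOC1=CC(=O)CCC1 | starting material
15 | 1-(1H-imidazol-1-yl)-2-[7-methoxy-2,2-dimethyl-6-(2-methylbut-3-en-2-yl)-1,3-benzodioxol-4-yl]ethan-1-one (not isolated) | O=C(Cc1cc(C(C)(C)C=C)c(OC)c2OC(C)(C)Oc12)n1ccnc1 | intermediate
16 | lithium 5-ethoxycyclohexa-1,5-dien-1-olate (kinetic dienolate of 14, not isolated) | [Li]OC1=CCCC(OCC)=C1 | intermediate
17 | rac-3-ethoxy-6-{2-[7-methoxy-2,2-dimethyl-6-(2-methylbut-3-en-2-yl)-1,3-benzodioxol-4-yl]acetyl}cyclohex-2-en-1-one (keto form drawn, largely enolised) | CCOC1=CC(=O)C(CC1)C(=O)Cc1cc(C(C)(C)C=C)c(OC)c2OC(C)(C)Oc12 | intermediate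
18 | 6-{3-(dimethylamino)-2-[7-methoxy-2,2-dimethyl-6-(2-methylbut-3-en-2-yl)-1,3-benzodioxol-4-yl]prop-2-enoyl}-3-ethoxycyclohex-2-en-1-one (push–pull alkene, geometry not fixed, not isolated) | CCOC1=CC(=O)C(CC1)C(=O)C(=CN(C)C)c1cc(C(C)(C)C=C)c(OC)c2OC(C)(C)Oc12 | intermediate
19 | 7-ethoxy-3-[7-methoxy-2,2-dimethyl-6-(2-methylbut-3-en-2-yl)-1,3-benzodioxol-4-yl]-5,6-dihydro-4H-chromen-4-one | CCOC1=CC2=C(CC1)C(=O)C(=CO2)c1cc(C(C)(C)C=C)c(OC)c2OC(C)(C)Oc12 | intermediate
20 | 3-[7-methoxy-2,2-dimethyl-6-(2-methylbut-3-en-2-yl)-1,3-benzodioxol-4-yl]-5,6-dihydro-4H-chromene-4,7(8H)-dione | O=C1CCC2=C(C1)OC=C(C2=O)c1cc(C(C)(C)C=C)c(OC)c2OC(C)(C)Oc12 | intermediate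
21 | 7-hydroxy-3-[7-methoxy-2,2-dimethyl-6-(2-methylbut-3-en-2-yl)-1,3-benzodioxol-4-yl]-4H-chromen-4-one | O=c1c(-c2cc(C(C)(C)C=C)c(OC)c3OC(C)(C)Oc23)coc2cc(O)ccc12 | intermediate
22 | 3-[2,3-dihydroxy-4-methoxy-5-(2-methylbut-3-en-2-yl)phenyl]-7-hydroxy-4H-chromen-4-one | C=CC(C)(C)c1cc(-c2coc3cc(O)ccc3c2=O)c(O)c(O)c1OC | target

Total step count: 12
Longest linear sequence: 12 steps (1 → 22); 3, 10 and 14 are bought.

Steps most likely to fail

Step 9. The aminomethylenation may stall once the enolised diketone has been deprotonated, the ring closure may not follow the condensation, or liberated dimethylamine may attack the ethoxy-bearing carbon. The fallback sets out from 17 and comes back at 21, so that steps 10 and 11 fall away. Ring A is aromatised first and ring C is then closed on a phenol by the classical deoxybenzoin protocol. Compound 17 is hydrolysed with 1 M HCl in THF to rac-4-[2-(Ar)acetyl]cyclohexane-1,3-dione F1. Its dienol is dehydrogenated with DDQ in dioxane to 1-(2,4-dihydroxyphenyl)-2-(Ar)ethan-1-one F2. Condensation of F2 with DMF dimethyl acetal in THF at 60 °C closes the pyranone on the 2-hydroxyl and should give 21.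

Step 3. Onward Cope migration of the allyl unit to the free para carbon, abnormal Claisen isomerisation and thermal closure of the product on its own alkene may all erode the ortho product. The fallback sets out from 2 and comes back at 7, and installs the tertiary allyl group by cross-coupling. Ortho-selective bromination of 2 (NBS, catalytic i-Pr2NH, CH2Cl2, 0 °C) gives 5-bromo-2,2-dimethyl-1,3-benzodioxol-4-ol F3. Methylation (MeI, K2CO3, DMF) gives 5-bromo-4-methoxy-2,2-dimethyl-1,3-benzodioxole F4. A Suzuki–Miyaura coupling of F4 with 3-methylbut-2-en-1-ylboronic acid pinacol ester, run with Pd(OAc)2 and a bulky biarylphosphine chosen for the branched (γ) product, K3PO4, THF–H2O, should give 7.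

Step 8. Proton transfer from the benzylic CH2 of the acyl donor to the basic dienolate, O-acylation, or a second acylation of the product may compete with C-acylation. The fallback sets out from 13 and comes back at 17, and uses an acyl donor that is less acidic and whose adduct does not collapse in the basic medium. Acid 13 is converted with CDI and MeNHOMe·HCl into N-methoxy-N-methyl-2-(Ar)acetamide F5. F5 is added to dienolate 16 (from 14 and LiN(i-Pr)2, THF, −78 → 0 °C); the lithium-chelated tetrahedral adduct persists until the quench and should release 17 only on work-up.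

Further compounds

F1 | step 9 | rac-4-{2-[7-methoxy-2,2-dimethyl-6-(2-methylbut-3-en-2-yl)-1,3-benzodioxol-4-yl]acetyl}cyclohexane-1,3-dione | O=C1CC(=O)C(CC1)C(=O)Cc1cc(C(C)(C)C=C)c(OC)c2OC(C)(C)Oc12
F2 | step 9 | 1-(2,4-dihydroxyphenyl)-2-[7-methoxy-2,2-dimethyl-6-(2-methylbut-3-en-2-yl)-1,3-benzodioxol-4-yl]ethan-1-one | O=C(Cc1cc(C(C)(C)C=C)c(OC)c2OC(C)(C)Oc12)c1ccc(O)cc1O
F3 | step 3 | 5-bromo-2,2-dimethyl-1,3-benzodioxol-4-ol | CC1(C)Oc2ccc(Br)c(O)c2O1
F4 | step 3 | 5-bromo-4-methoxy-2,2-dimethyl-1,3-benzodioxole | COc1c(Br)ccc2OC(C)(C)Oc12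
F5 | step 8 | N-methoxy-N-methyl-2-[7-methoxy-2,2-dimethyl-6-(2-methylbut-3-en-2-yl)-1,3-benzodioxol-4-yl]acetamide | CON(C)C(=O)Cc1cc(C(C)(C)C=C)c(OC)c2OC(C)(C)Oc12
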